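If I had to give the ratio of target to other capture product in the flask now, I started from the three earlier runs.

| flask | starting material | first nucleophile | gas | remark | time |
|---|---|---|---|---|---|
| north-west | 0.25 mM | 0.525 mM | 0.15 mM (held) | run made earlier |  |
| east | 1 mM | 0.525 mM | 0.15 mM (held) | run made earlier |  |
| south | 0.50 mM | 1.1 mM | 0.15 mM (held) | run made earlier |  |
| flask | 0.50 mM | 0.525 mM | 0.15 mM (held) |  | 3.0 h |

- north-west (time / h: target / %, other capture product / %): 0.500: 17.4, 81.8; 1.00: 17.8, 81.9; 1.50: 18.4, 81.6; 2.00: 18.3, 82.0; 2.50: 18.5, 81.7; 3.00: 19.0, 81.7
- east (time / h: target / %, other capture product / %): 0.200: 15.5, 80.8; 0.667: 16.2, 83.3; 1.00: 18.3, 83.5; 1.50: 16.6, 83.3; 2.50: 15.5, 84.0; 3.00: 16.0, 83.1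
- south (time / h: target / %, other capture product / %): 0.250: 31.2, 68.5; 0.417: 31.3, 69.3; 0.833: 31.9, 69.1; 1.50: 32.1, 69.9; 3.00: 31.6, 68.3

(readings scatter by 0.5 percentage points)

- ratio of target to other capture product at 12 s
- ratio of target to other capture product at 6.0 min
- ratio of target to other capture product at 3.0 h

- at the start none of second nucleophile is dissolved
- candidate steps: starting material <-> intermediate; first nucleophile + intermediate -> target; second nucleophile + intermediate -> other capture product; first nucleophile -> decomposition product; gas <-> second nucleophile

In the candidate steps target and other capture product both form from the intermediate, so I carried one quantity, the selectivity factor: with the gas held at 0.15 mM, the ratio of target to other capture product divided by the mean [first nucleophile] during capture. I assumed that [first nucleophile] fell during capture by the target formed, and so took its mean as the charge less half of that target, 1.02 mM in the south run. The last south reading then put the factor at 0.453 mM⁻¹.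

For the flask I assumed target near the last north-west reading of 19.0%, which made the mean [first nucleophile] 0.478 mM. My own reckoning therefore gave a late ratio of 0.216.

The forecast gave 0.33 at 12 s, with a range of 0.23 to 1, then 0.218 at 6.0 min and 0.212 at 3.0 h, the last slightly lower than mine. Its reason for the high early value was: “the second nucleophile may still be building up”.

The flask gave 0.285, 0.218 and 0.213.

    starting material ⇌ intermediate (K = 0.00610, k = 0.0320 s⁻¹)
    first nucleophile + intermediate → target (k = 340 M⁻¹ s⁻¹)
    second nucleophile + intermediate → other capture product (k = 5200 M⁻¹ s⁻¹)
    first nucleophile → decomposition product (k = 2.40 × 10⁻⁵ s⁻¹)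
    gas ⇌ second nucleophile, rate k5*(csat - [second nucleophile]) (kL = 0.450 s⁻¹)

The two parted at 12 s, where the forecast stood higher than the flask; by uptake of gas alone, the gap between [second nucleophile] and its saturation concentration halves every 1.54 s. In a neighbour, the same flask but with 1.3 mM of first nucleophile, target ended at 35.0%, so the selectivity factor of 0.453 mM⁻¹ gave 0.549, and that neighbour's ratio at 3.0 h was 0.539.

The readings are calculated from invented constants; noise was put on by code.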